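**Retrosynthetic overview**

1. Ring labels: ring A = benzo ring of the quinone; ring B = quinone ring (C1(=O), C2(OAr), C3(H), C4(=O), C4a, C8a); ring C = fully substituted naphthol ring; ring D = its benzo ring. Rubioncolin C ⇒ CO + a 1-(2-iodophenyl)-2-aryloxyprop-2-en-1-one: ring B is cut at C3–C4 (ring closure) and at C4–C4a (CO insertion).
2. Enabling feature: in ring B the carbonyl carbon C4 lies between benzo carbon C4a and C3. C3 is the only hydrogen-bearing carbon of that ring and the free terminus of the C2(OAr)=C3 enol-ether bond conjugated to C1=O. C4 can therefore enter as CO on an aryl–palladium bond at C4a, close onto C3 in the 6-endo mode, and reach the quinone level directly by loss of HPdI.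
3. Enone ⇒ α-aryloxy ketone + CH2O (C3 by α-methylenation) ⇒ 4-OH of the prenylated naphthohydroquinone ester + 2-bromo-1-(2-iodophenyl)ethanone (Williamson, C2–O bond).
4. Prenylated hydroquinone ester ⇒ methyl 1,4-dihydroxy-2-naphthoate + 2-methylbut-3-en-2-ol (Friedel–Crafts at C3 of ring C); bromoketone ⇒ 2'-iodoacetophenone.
5. Ring order: rings C/D and ring A are bought intact; ring B is the only ring made and is closed last.

Key step: step 5

Remark: the three starting materials (methyl 1,4-dihydroxy-2-naphthoate, 2-methylbut-3-en-2-ol, 2'-iodoacetophenone) are taken as commercial; the chelated 1-OH of ring C is carried unprotected throughout.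

**Route**

Step 1
Reactants: 1 methyl 1,4-dihydroxy-2-naphthoate; 2 2-methylbut-3-en-2-ol
Product: 3 methyl 1,4-dihydroxy-3-(3-methylbut-2-en-1-yl)-2-naphthoate
Conditions: BF3·OEt2 (0.3 equiv), dioxane, 20 °C, Ar
Reagents that add atoms: none
Why: Friedel–Crafts allylation of a hydroquinone (the reaction type used to prenylate naphthohydroquinones of the vitamin K series): the dimethylallyl cation from 2 and BF3 attacks through its primary terminus at C3, the only free position of the oxygenated ring and ortho to the 4-OH, and no stereocentre is formed.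

Step 2
Reactants: 4 1-(2-iodophenyl)ethan-1-one
Product: 5 2-bromo-1-(2-iodophenyl)ethan-1-one
Conditions: Br2 (1.0 equiv), AcOH, 20 °C
Reagents that add atoms: bromine, BrBr
Why: Acid-catalysed α-bromination of an aryl methyl ketone through its enol, which should stop at the monobromide because the bromoketone enolises more slowly and the iodoarene ring is deactivated towards bromine.

Step 3
Reactants: 3 methyl 1,4-dihydroxy-3-(3-methylbut-2-en-1-yl)-2-naphthoate; 5 2-bromo-1-(2-iodophenyl)ethan-1-one
Product: 6 methyl 1-hydroxy-4-[2-(2-iodophenyl)-2-oxoethoxy]-3-(3-methylbut-2-en-1-yl)-2-naphthoate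
Conditions: K2CO3 (1.1 equiv), degassed acetone, 40 °C, Ar
Reagents that add atoms: none
Why: Williamson ether synthesis with a phenacyl bromide: the 1-OH is tied up in a hydrogen bond to the ester carbonyl and is a poor nucleophile, so the free 4-OH (both of whose ortho carbons are blocked against C-alkylation) should be etherified, while exclusion of air keeps the hydroquinone from oxidising.

Step 4
Reactants: 6 methyl 1-hydroxy-4-[2-(2-iodophenyl)-2-oxoethoxy]-3-(3-methylbut-2-en-1-yl)-2-naphthoate
Product: 8 methyl 1-hydroxy-4-{[3-(2-iodophenyl)-3-oxoprop-1-en-2-yl]oxy}-3-(3-methylbut-2-en-1-yl)-2-naphthoate, via Mannich base 7 (not isolated)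
Conditions: (CH2O)n (2 equiv), i-Pr2NH·CF3CO2H (1 equiv), CF3CO2H (10 mol %), THF, reflux
Reagents that add atoms: paraformaldehyde (reacts as formaldehyde), C=O
Why: Mannich condensation followed by β-elimination (direct α-methylenation of a ketone): the OCH2 group is the only enolisable position, its enol adds to the iminium ion from formaldehyde and i-Pr2NH to give 7, and loss of the amine gives the conjugated 1,1-disubstituted enone, the transient stereocentre of 7 being destroyed.

Step 5
Reactants: 8 methyl 1-hydroxy-4-{[3-(2-iodophenyl)-3-oxoprop-1-en-2-yl]oxy}-3-(3-methylbut-2-en-1-yl)-2-naphthoate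
Product: 11 rubioncolin C, via aroylpalladium iodide 9 (not isolated), via cyclised palladium enolate 10 (not isolated)
Conditions: PdCl2(PPh3)2 (5 mol %), i-Pr2NEt (2 equiv), CO (40 atm), MeCN–toluene 1:1 (0.02 M), 90 °C
Reagents that add atoms: carbon monoxide, [C-]#[O+]
Why: Zerovalent palladium (formed in the flask from PdCl2(PPh3)2, amine and CO) inserts into the aryl C–I bond of 8 and takes up CO to give 9, whose acyl carbon (the future C4) adds to the terminal CH2 (C3) of the α-aryloxy enone to give the six-membered palladium enolate 10; syn β-hydride elimination from C3 then sets the C2=C3 double bond of the quinone directly, and i-Pr2NEt takes up HI to return zerovalent palladium. The closest known reaction type is the palladium-catalysed carbonylative cyclisation (cyclic acylpalladation) of 2-iodoaryl alkenyl ketones to 1,4-naphthoquinones. Ring B closes in the 6-endo-trig mode through the C3–C4 bond, the C4–C4a bond having been made just before by CO insertion. No stereocentre remains, since the one at C2 of 10 is lost on elimination. The step needs CO uptake before any direct Heck closure and 6-endo rather than 5-exo acyl delivery: the first is secured by CO pressure and by the strained 4-exo and 5-endo alternatives open to the arylpalladium, the second by the enone polarisation that sends the acyl group to the β-carbon and palladium to the α-carbon as an enolate, and by the fully substituted C2, where exo attack would build a quaternary centre and leave a CH2–Pd species without β-hydrogen. The chelated 1-OH of ring C is a poor nucleophile, and high dilution in alcohol-free solvent should keep intermolecular ester formation from 9 from competing.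

**Compound list**

1 | methyl 1,4-dihydroxy-2-naphthoate | COC(=O)c1cc(O)c2ccccc2c1O | starting material
2 | 2-methylbut-3-en-2-ol | CC(C)(O)C=C | starting material
3 | methyl 1,4-dihydroxy-3-(3-methylbut-2-en-1-yl)-2-naphthoate | COC(=O)c1c(CC=C(C)C)c(O)c2ccccc2c1O | intermediate
4 | 1-(2-iodophenyl)ethan-1-one (2'-iodoacetophenone) | CC(=O)c1ccccc1I | starting material
5 | 2-bromo-1-(2-iodophenyl)ethan-1-one | O=C(CBr)c1ccccc1I | intermediate
6 | methyl 1-hydroxy-4-[2-(2-iodophenyl)-2-oxoethoxy]-3-(3-methylbut-2-en-1-yl)-2-naphthoate | COC(=O)c1c(CC=C(C)C)c(OCC(=O)c2ccccc2I)c2ccccc2c1O | intermediate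
7 | Mannich base: methyl 4-{[3-(diisopropylamino)-1-(2-iodophenyl)-1-oxopropan-2-yl]oxy}-1-hydroxy-3-(3-methylbut-2-en-1-yl)-2-naphthoate (racemic, not isolated) | COC(=O)c1c(CC=C(C)C)c(OC(CN(C(C)C)C(C)C)C(=O)c2ccccc2I)c2ccccc2c1O | intermediate
8 | methyl 1-hydroxy-4-{[3-(2-iodophenyl)-3-oxoprop-1-en-2-yl]oxy}-3-(3-methylbut-2-en-1-yl)-2-naphthoate | COC(=O)c1c(CC=C(C)C)c(OC(=C)C(=O)c2ccccc2I)c2ccccc2c1O | intermediate
9 | aroylpalladium iodide from 8 and CO (divalent palladium, PPh3 ligands not drawn, not isolated) | COC(=O)c1c(CC=C(C)C)c(OC(=C)C(=O)c2ccccc2C(=O)[Pd]I)c2ccccc2c1O | intermediate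
10 | cyclised palladium enolate, C2-bound 2-aryloxy-1,4-dioxo-1,2,3,4-tetrahydronaphthalen-2-ylpalladium iodide (divalent palladium, PPh3 ligands not drawn, racemic, not isolated) | COC(=O)c1c(CC=C(C)C)c(OC2([Pd]I)CC(=O)c3ccccc3C2=O)c2ccccc2c1O | intermediate
11 | rubioncolin C, methyl 4-[(1,4-dioxo-1,4-dihydronaphthalen-2-yl)oxy]-1-hydroxy-3-(3-methylbut-2-en-1-yl)-2-naphthoate | COC(=O)c1c(CC=C(C)C)c(OC2=CC(=O)c3ccccc3C2=O)c2ccccc2c1O | target

**Step count and risks**

Total step count: 5. Longest linear sequence: 4 (steps 1, 3, 4, 5; the branch through steps 2, 3, 4, 5 is equally long).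

Steps most likely to fail:

1. Step 5. The aroylpalladium species may be intercepted before ring closure, by esterification with a phenolic OH of a second molecule or by reduction. Acyl delivery may go in the 5-exo mode. The captodative enone may also oligomerise thermally before oxidative addition. Fallback: the ether bond is made onto a preformed quinone instead of closing ring B. Setting out from 3, the phenoxide (K2CO3, DMF, 0 °C, Ar) is added slowly to commercial 2-bromo-1,4-naphthoquinone, so that addition–elimination at the free 4-OH outruns electron transfer from the hydroquinone. This should give 11 directly, where it comes back to the route; it makes no compound beyond the list (F0).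

2. Step 1. Acid may cyclise the new prenyl chain onto the neighbouring 4-OH (chroman formation). O-allylation or a second alkylation may compete, and the hydroquinone may be oxidised by air. Fallback: a Claisen route that sets out from 1. O-Alkylation of the free 4-OH with 3-chloro-3-methylbut-1-yne (K2CO3, KI cat., acetone, reflux) should give methyl 1-hydroxy-4-[(2-methylbut-3-yn-2-yl)oxy]-2-naphthoate F1. Semihydrogenation (H2, Pd/CaCO3 poisoned with Pb(OAc)2, quinoline, EtOAc, 20 °C) should give methyl 1-hydroxy-4-[(2-methylbut-3-en-2-yl)oxy]-2-naphthoate F2. Heating in PhNEt2 at 120 °C should then effect aromatic Claisen rearrangement to the only free ortho carbon (C3) with allyl inversion, returning to the route at 3 without any acid.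

3. Step 4. Under prolonged reflux the amine may add back to the product enone or the enone may oligomerise. A second aminomethylation may occur, and formaldehyde may attack the prenyl double bond under acid (Prins-type). Fallback: a stepwise, base-mediated sequence at low temperature that sets out from 6. Crossed aldol with one equivalent of aqueous formaldehyde (K2CO3, THF–EtOH, 20 °C) should give methyl 1-hydroxy-4-{[3-hydroxy-1-(2-iodophenyl)-1-oxopropan-2-yl]oxy}-3-(3-methylbut-2-en-1-yl)-2-naphthoate F3 (racemic). MsCl and Et3N in CH2Cl2 at −20 °C should give the primary mesylate methyl 1-hydroxy-4-{[1-(2-iodophenyl)-3-(methylsulfonyloxy)-1-oxopropan-2-yl]oxy}-3-(3-methylbut-2-en-1-yl)-2-naphthoate F4 (racemic). With excess Et3N on warming to 0 °C, F4 should eliminate and return to the route at 8.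

**Further compounds**

F0 | step 5 | none | none
F1 | step 1 | methyl 1-hydroxy-4-[(2-methylbut-3-yn-2-yl)oxy]-2-naphthoate | COC(=O)c1cc(OC(C)(C)C#C)c2ccccc2c1O
F2 | step 1 | methyl 1-hydroxy-4-[(2-methylbut-3-en-2-yl)oxy]-2-naphthoate | COC(=O)c1cc(OC(C)(C)C=C)c2ccccc2c1O
F3 | step 4 | methyl 1-hydroxy-4-{[3-hydroxy-1-(2-iodophenyl)-1-oxopropan-2-yl]oxy}-3-(3-methylbut-2-en-1-yl)-2-naphthoate (racemic) | COC(=O)c1c(CC=C(C)C)c(OC(CO)C(=O)c2ccccc2I)c2ccccc2c1O
F4 | step 4 | methyl 1-hydroxy-4-{[1-(2-iodophenyl)-3-(methylsulfonyloxy)-1-oxopropan-2-yl]oxy}-3-(3-methylbut-2-en-1-yl)-2-naphthoate (racemic) | COC(=O)c1c(CC=C(C)C)c(OC(COS(C)(=O)=O)C(=O)c2ccccc2I)c2ccccc2c1O
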